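Want Q, the complex with one ligand exchanged. X, the complex, takes up G and gives off D to make Q, then E and J with two and three exchanged, and two X may join to Z. Ash is the flask asked about; alder is an earlier, colder run.

| flask | X | G | temperature | remark | time |
|---|---|---|---|---|---|
| ash | 0.099 M | 0.099 M | 25 °C | the very flask that is asked about, followed so far |  |
| alder | 0.050 M | 0.099 M | 10 °C | run made earlier |  |
| flask | 0.099 M | 0.0990 M | 25 °C |  | 3.0 h |

| run | time / min | Q / % | X / % |
|---|---|---|---|
| ash | 50.0 | 36 | 52 |
| ash | 90.0 | 28 | 50 |
| ash | 150 | 22 | 55 |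
| ash | 180 | 20 | 60 |
| alder | 6.00 | 8 | 88 |
| alder | 15.0 | 23 | 73 |
| alder | 30.0 | 36 | 58 |
| alder | 80.0 | 52 | 34 |

(scatter of a reading: 2 percentage points)

- a species is counted by the X in it: one Z counts as two
- Q that was removed still counts
- steps thought possible: X + G <-> D + Q; Q + G <-> D + E; E + G <-> D + J; 2 X -> Z
- additions bring no volume worth counting

- west: change nothing and wait 6.0 h more
- north-west: at 3.0 h add G, 50.0% of the amount charged, then wait 6.0 h
- north-east: at 3.0 h take out 90% of the Q then present, then wait 6.0 h
- south-east: at 3.0 h raise the temperature by 20 K, then wait 6.0 h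

1. Q, in percent of the X first charged, at 3.0 h
2. the remedy with the largest gain of Q, or "none" below 2 percentage points (west / north-west / north-east / south-east / none)
3. Q present, with what was taken out counted in, in percent of the X first charged, after west
4. Q present, with what was taken out counted in, in percent of the X first charged, after south-east

Read ash at 180 min: Q 20%, X 60%. X is climbing back while Q sinks, so don't extrapolate a decay; look for a balance. Add the steps: 3 Q can become two X plus J, and G and D cancel. Count the remainder in ash, 20.0%, as J. That gives 9.00 for the redistribution quotient R, X times X times J over Q cubed, the reaction quotient of this disproportionation.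

Set the zero of the scale: with 3 sites exchanging at random, R is 0.0370 whatever share has exchanged. Ash reads 243 times that, so it strongly prefers the ends over Q.

Object: R isn't constant. At 90.0 min ash reads 2.51, less than now. Then grant the same climb again over the next 6.0 h, to 32.3. Q goes as the cube root of X·X·J over R, so with X and J held it falls just to 13.1%.

Object again: X and J grow as Q goes. Put them in, two X and one J for every 3 Q, and Q comes to 14.2%. Commit to that for west.

The forecast says 20% now, north-east as the remedy, 6% after west and 3% after south-east, on the ground that “Q decays at about 0.004 per min”. The two differ on west: in this reckoning, its 6% asks R to reach 549.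

The flask gives 19.5% now and north-east as best, with a gain of 10 percentage points; west leaves 15.4% and south-east 9.82%.

    X + G ⇌ D + Q (K = 2.10, k = 0.850 M⁻¹ min⁻¹, Ea = 65.0 kJ mol⁻¹, ΔH = −32.0 kJ mol⁻¹)
    Q + G ⇌ D + E (K = 1.10, k = 0.280 M⁻¹ min⁻¹, Ea = 67.0 kJ mol⁻¹, ΔH = −15.0 kJ mol⁻¹)
    E + G ⇌ D + J (K = 80.0, k = 2.20 M⁻¹ min⁻¹, Ea = 69.0 kJ mol⁻¹, ΔH = −4.00 kJ mol⁻¹)
    2 X → Z (k = 0.00130 M⁻¹ min⁻¹, Ea = 61.0 kJ mol⁻¹)
    (constants at 25 °C)

These constants put R at rest at 20.0, against 9.00 read in ash and 549 for the forecast's Q. The simulated state of the flask at 1800 min gives 19.7, with Q at 13.9%. The neighbouring flask, charged with 0.025 M of X, holds X 10.5%, Q 13.2% and J 73.5% at 180 min, so its R is 3.55, lower than the resting value and than the 9.00 read in ash, and 95.9 times the zero.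

The earlier runs and the new flask were computed on assumed constants; noise was put on by code.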